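## Retrosynthetic overview
1. Target 17 ⇐ O-debenzylation of 16. 16 ⇐ reduction of the C3 carboxamide to CH2OH, after an aryl–copper opening of spiro-epoxide 13 at its CH2 (makes ArCH2–C4 and frees the C4–OH).
2. 13 ⇐ face-selective epoxidation of the exocyclic alkene of 4-methylideneoxolane 12.
3. 12 ⇐ stepwise, iodide-relayed ring expansion (3→5) of methylenecyclopropane amide 9 with aldehyde 6. This forms C2–C3 and O1–C5 and sets C2 and C3.
4. Aldehyde 6 and Grignard reagent 14 both come from bromide 4, made from catechol by O-methylation, para-bromination and O-benzylation.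
5. Ring order: cyclopropane (bought) → oxolane (step 6). The oxirane of step 7 is transient and is opened in step 8.

Assumption: racemic acid 7 is bought as a catalogue building block, and the box antipode that gives (2R,3R)-12 is fixed by a test run.

## Route

Step 1
Reactants: 1 benzene-1,2-diol (catechol)
Product: 2 2-methoxyphenol
Conditions: MeI (1.0 equiv), K2CO3 (1.0 equiv), acetone, reflux; distillation
Reagents that add atoms: iodomethane, CI
Why: Williamson ether synthesis with one equivalent of MeI alkylates the catechol monoanion once, and a little dimethyl ether and unreacted 1 are removed by base extraction and distillation.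

Step 2
Reactants: 2 2-methoxyphenol
Product: 3 4-bromo-2-methoxyphenol
Conditions: NBS (1.0 equiv), MeCN, 0 °C
Reagents that add atoms: N-bromosuccinimide, O=C1CCC(=O)N1Br
Why: In this electrophilic aromatic bromination the free OH is the strongest director, so NBS in MeCN substitutes para to it.

Step 3
Reactants: 3 4-bromo-2-methoxyphenol
Product: 4 1-(benzyloxy)-4-bromo-2-methoxybenzene
Conditions: BnBr, K2CO3, DMF, 23 °C
Reagents that add atoms: benzyl bromide, BrCc1ccccc1
Why: Williamson benzylation masks the phenol for the organometallic steps and is removed by hydrogenolysis at the end.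

Step 4
Reactants: 4 1-(benzyloxy)-4-bromo-2-methoxybenzene
Product: 6 4-(benzyloxy)-3-methoxybenzaldehyde, via aryllithium 5 (not isolated)
Conditions: n-BuLi, THF, −78 °C; DMF, −78 → 0 °C; aq HCl
Reagents that add atoms: N,N-dimethylformamide, CN(C)C=O
Why: Fast Br–Li exchange followed by Bouveault formylation places the formyl group exactly where the bromine was.

Step 5
Reactants: 7 2-methylidenecyclopropane-1-carboxylic acid (racemic)
Product: 9 2-methylidene-N,N-diphenylcyclopropane-1-carboxamide, via acid chloride 8 (not isolated)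
Conditions: (COCl)2, DMF (cat.), CH2Cl2, 0 → 23 °C; then Ph2NH, Et3N, DMAP (cat.), CH2Cl2, 23 °C
Reagents that add atoms: diphenylamine, c1ccc(Nc2ccccc2)cc1
Why: N-acylation through the acid chloride installs the Mg-binding, moderately electron-withdrawing diphenylamide that activates the ring, and the stereocentre of 7 does not matter because step 6 destroys it.

Step 6
Reactants: 9 2-methylidene-N,N-diphenylcyclopropane-1-carboxamide; 6 4-(benzyloxy)-3-methoxybenzaldehyde
Product: 12 (2R,3R)-2-[4-(benzyloxy)-3-methoxyphenyl]-4-methylidene-N,N-diphenyloxolane-3-carboxamide, via iodo dienolate 10 (not isolated), via syn-aldolate 11 (not isolated)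
Conditions: MgI2 (30 mol %), Ph-box (33 mol %, enantiomer chosen for (2R,3R)-12), 4 Å MS, THF, 50 °C; one recrystallisation (EtOAc–heptane)
Reagents that add atoms: none
Why: Proposed new method: catalytic enantioselective ring expansion of a methylenecyclopropane amide with an aryl aldehyde. Mg(II) binds the amide C=O and iodide opens the strained ring at CH2 (SN2/SN2′, degenerate) to the achiral Z(O)-dienolate/allyl iodide 10, so racemic 9 converges. The C2-symmetric box–Mg enolate keeps two cis sites free for the aldehyde, so a closed Zimmerman–Traxler chair gives syn-aldolate 11 on one face (α-attack, not γ-attack, as is usual for diphenylamides). Irreversible 5-exo-tet O-alkylation of the allyl iodide then returns MgI2 and turns syn-11 into the 2,3-trans oxolane, setting C2 and C3. The closest known reaction type is the MgI2-mediated ring expansion of methylenecyclopropyl amides with aldimines and aryl aldehydes (racemic); its box·MgI2 version has been shown only for N-sulfonyl aldimines.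

Step 7
Reactants: 12 (2R,3R)-2-[4-(benzyloxy)-3-methoxyphenyl]-4-methylidene-N,N-diphenyloxolane-3-carboxamide
Product: 13 (3S,6R,7S)-6-[4-(benzyloxy)-3-methoxyphenyl]-N,N-diphenyl-1,5-dioxaspiro[2.4]heptane-7-carboxamide
Conditions: dimethyldioxirane (1.2 equiv, acetone solution), CH2Cl2, −20 → 0 °C
Reagents that add atoms: dimethyldioxirane, CC1(C)OO1
Why: In this sterically controlled dioxirane epoxidation the bulky CONPh2 on the neighbouring C3 screens its own face and the reagent has no O–H for the carbonyl to steer, so oxygen arrives anti to the C3 substituent and sets the C4–O configuration of the target.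

Step 8
Reactants: 13 (3S,6R,7S)-6-[4-(benzyloxy)-3-methoxyphenyl]-N,N-diphenyl-1,5-dioxaspiro[2.4]heptane-7-carboxamide; 4 1-(benzyloxy)-4-bromo-2-methoxybenzene
Product: 16 (3R,4S,5R)-5-[4-(benzyloxy)-3-methoxyphenyl]-3-{[4-(benzyloxy)-3-methoxyphenyl]methyl}-4-(hydroxymethyl)oxolan-3-ol, via aryl Grignard reagent 14 (not isolated), via alkoxide amide 15 (not isolated)
Conditions: 4, Mg, THF, 45 °C (second flask); CuI (10 mol %), 13, THF, −30 → 0 °C; then LiAlH4, 0 → 23 °C, same pot; aq NaOH work-up
Reagents that add atoms: none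
Why: Copper-catalysed SN2 opening occurs only at the unhindered epoxide CH2, so C4 keeps its configuration, and hydride reduction of the N,N-diphenylamide then proceeds with C–N cleavage to the primary alcohol because Ph2N⁻ leaves from the tetrahedral intermediate while C3 is untouched.

Step 9
Reactants: 16 (3R,4S,5R)-5-[4-(benzyloxy)-3-methoxyphenyl]-3-{[4-(benzyloxy)-3-methoxyphenyl]methyl}-4-(hydroxymethyl)oxolan-3-ol
Product: 17 (3R,4S,5R)-5-(4-hydroxy-3-methoxyphenyl)-3-[(4-hydroxy-3-methoxyphenyl)methyl]-4-(hydroxymethyl)oxolan-3-ol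
Conditions: H2 (1 atm), 10 % Pd/C, EtOAc–EtOH, 23 °C, stopped at full conversion
Reagents that add atoms: none
Why: Catalytic hydrogenolysis removes aryl benzyl ethers much faster than it cleaves the cyclic secondary benzylic C–O bond under neutral conditions, and no stereocentre is touched.

## Compound list
1 | benzene-1,2-diol (catechol) | Oc1ccccc1O | starting material
2 | 2-methoxyphenol | COc1ccccc1O | intermediate
3 | 4-bromo-2-methoxyphenol | COc1cc(Br)ccc1O | intermediate
4 | 1-(benzyloxy)-4-bromo-2-methoxybenzene | COc1cc(Br)ccc1OCc1ccccc1 | intermediate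
5 | [4-(benzyloxy)-3-methoxyphenyl]lithium | COc1cc([Li])ccc1OCc1ccccc1 | intermediate
6 | 4-(benzyloxy)-3-methoxybenzaldehyde | COc1cc(C=O)ccc1OCc1ccccc1 | intermediate
7 | 2-methylidenecyclopropane-1-carboxylic acid (racemic) | C=C1CC1C(=O)O | starting material
8 | 2-methylidenecyclopropane-1-carbonyl chloride (racemic) | C=C1CC1C(=O)Cl | intermediate
9 | 2-methylidene-N,N-diphenylcyclopropane-1-carboxamide (racemic) | C=C1CC1C(=O)N(c1ccccc1)c1ccccc1 | intermediate
10 | iodomagnesium (Z)-enolate of 3-(iodomethyl)-N,N-diphenylbut-3-enamide (box ligand on Mg omitted) | C=C(CI)/C=C(\O[Mg]I)N(c1ccccc1)c1ccccc1 | intermediate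
11 | iodomagnesium syn-aldolate, 2-{[4-(benzyloxy)-3-methoxyphenyl](oxido)methyl}-3-(iodomethyl)-N,N-diphenylbut-3-enamide (box ligand omitted) | I[Mg]O[C@@H](c1ccc(OCc2ccccc2)c(OC)c1)[C@@H](C(=C)CI)C(=O)N(c1ccccc1)c1ccccc1 | intermediate
12 | (2R,3R)-2-[4-(benzyloxy)-3-methoxyphenyl]-4-methylidene-N,N-diphenyloxolane-3-carboxamide | C=C1CO[C@@H](c2ccc(OCc3ccccc3)c(OC)c2)[C@@H]1C(=O)N(c1ccccc1)c1ccccc1 | intermediate
13 | (3S,6R,7S)-6-[4-(benzyloxy)-3-methoxyphenyl]-N,N-diphenyl-1,5-dioxaspiro[2.4]heptane-7-carboxamide | C1[C@]2(O1)CO[C@@H](c3ccc(OCc4ccccc4)c(OC)c3)[C@@H]2C(=O)N(c3ccccc3)c3ccccc3 | intermediate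
14 | [4-(benzyloxy)-3-methoxyphenyl]magnesium bromide | COc1cc([Mg]Br)ccc1OCc1ccccc1 | intermediate
15 | bromomagnesium alkoxide of (2R,3S,4R)-2-[4-(benzyloxy)-3-methoxyphenyl]-4-{[4-(benzyloxy)-3-methoxyphenyl]methyl}-4-hydroxy-N,N-diphenyloxolane-3-carboxamide | COc1cc(C[C@]2(O[Mg]Br)CO[C@@H](c3ccc(OCc4ccccc4)c(OC)c3)[C@@H]2C(=O)N(c3ccccc3)c3ccccc3)ccc1OCc1ccccc1 | intermediate
16 | (3R,4S,5R)-5-[4-(benzyloxy)-3-methoxyphenyl]-3-{[4-(benzyloxy)-3-methoxyphenyl]methyl}-4-(hydroxymethyl)oxolan-3-ol | COc1cc(C[C@]2(O)CO[C@@H](c3ccc(OCc4ccccc4)c(OC)c3)[C@@H]2CO)ccc1OCc1ccccc1 | intermediate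
17 | (3R,4S,5R)-5-(4-hydroxy-3-methoxyphenyl)-3-[(4-hydroxy-3-methoxyphenyl)methyl]-4-(hydroxymethyl)oxolan-3-ol | COc1cc(C[C@]2(O)CO[C@@H](c3ccc(O)c(OC)c3)[C@@H]2CO)ccc1O | target

## Step count and risks
Total step count: 9.
Longest linear sequence: 8 (steps 1, 2, 3, 4, 6, 7, 8, 9). Step 5 is a one-step side branch.

**Step 6 (the proposed new step).** The ee may be low because free MgI2 catalyses a racemic background reaction and the aldol is reversible at 50 °C, and the electron-rich aldehyde may react slowly. The fallback uses known chemistry and gives up catalyst control. It sets out from 9 and 6 and runs the established ring expansion with achiral MgI2 alone in hot THF. This gives 12 together with its mirror image (2S,3S)-2-[4-(benzyloxy)-3-methoxyphenyl]-4-methylidene-N,N-diphenyloxolane-3-carboxamide F1. The two antipodes are separated by preparative chromatography on a chiral stationary phase, and the route is rejoined at 12.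

**Step 7.** The 2-aryl group lies on the face that has to be attacked, so the facial ratio may be modest, and the dioxirane may also touch the electron-rich rings. The fallback sets out from 12 and replaces direct oxygen transfer by dihydroxylation and ring closure.
- OsO4 (cat.)/NMO, a bulkier and arene-tolerant oxidant, gives (2R,3S,4S)-2-[4-(benzyloxy)-3-methoxyphenyl]-4-hydroxy-4-(hydroxymethyl)-N,N-diphenyloxolane-3-carboxamide F2, whose C4 epimer can be removed by crystallisation or chromatography.
- TsCl/pyridine sulfonylates only the primary hydroxyl to give {(3R,4S,5R)-5-[4-(benzyloxy)-3-methoxyphenyl]-4-(diphenylcarbamoyl)-3-hydroxyoxolan-3-yl}methyl 4-methylbenzenesulfonate F3.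
- DBU in CH2Cl2 closes the oxirane without touching C4–O, and the route is rejoined at 13.

**Step 8.** The Grignard reagent may add to the activated amide, or it may deprotonate C3, which leads to β-elimination that opens the epoxide or the oxolane. The fallback sets out from 12 and 4, avoids any aryl-metal reagent, bypasses 13–15 and comes back at 16.
- Heck arylation (Pd(OAc)2, P(o-tol)3, Et3N, DMF, 100 °C) gives (2R,3R,4Z)-2-[4-(benzyloxy)-3-methoxyphenyl]-4-{[4-(benzyloxy)-3-methoxyphenyl]methylidene}-N,N-diphenyloxolane-3-carboxamide F4.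
- Dimethyldioxirane epoxidises F4 anti to the C3 amide to give (2S,3R,6R,7S)-2,6-bis[4-(benzyloxy)-3-methoxyphenyl]-N,N-diphenyl-1,5-dioxaspiro[2.4]heptane-7-carboxamide F5.
- LiAlH4 opens the epoxide at the secondary benzylic carbon (leaving the tertiary C4–OH) and reduces the amide in the same operation, which gives 16.

## Further compounds
F1 | step 6 | (2S,3S)-2-[4-(benzyloxy)-3-methoxyphenyl]-4-methylidene-N,N-diphenyloxolane-3-carboxamide | C=C1CO[C@H](c2ccc(OCc3ccccc3)c(OC)c2)[C@H]1C(=O)N(c1ccccc1)c1ccccc1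
F2 | step 7 | (2R,3S,4S)-2-[4-(benzyloxy)-3-methoxyphenyl]-4-hydroxy-4-(hydroxymethyl)-N,N-diphenyloxolane-3-carboxamide | OC[C@]1(O)CO[C@@H](c2ccc(OCc3ccccc3)c(OC)c2)[C@@H]1C(=O)N(c1ccccc1)c1ccccc1
F3 | step 7 | {(3R,4S,5R)-5-[4-(benzyloxy)-3-methoxyphenyl]-4-(diphenylcarbamoyl)-3-hydroxyoxolan-3-yl}methyl 4-methylbenzenesulfonate | Cc1ccc(cc1)S(=O)(=O)OC[C@]1(O)CO[C@@H](c2ccc(OCc3ccccc3)c(OC)c2)[C@@H]1C(=O)N(c1ccccc1)c1ccccc1
F4 | step 8 | (2R,3R,4Z)-2-[4-(benzyloxy)-3-methoxyphenyl]-4-{[4-(benzyloxy)-3-methoxyphenyl]methylidene}-N,N-diphenyloxolane-3-carboxamide | COc1cc(\C=C2/CO[C@@H](c3ccc(OCc4ccccc4)c(OC)c3)[C@@H]2C(=O)N(c3ccccc3)c3ccccc3)ccc1OCc1ccccc1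
F5 | step 8 | (2S,3R,6R,7S)-2,6-bis[4-(benzyloxy)-3-methoxyphenyl]-N,N-diphenyl-1,5-dioxaspiro[2.4]heptane-7-carboxamide | COc1cc([C@@H]5O[C@]52CO[C@@H](c3ccc(OCc4ccccc4)c(OC)c3)[C@@H]2C(=O)N(c3ccccc3)c3ccccc3)ccc1OCc1ccccc1
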